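**Plan**

1. Retrosynthetic cuts, in order: the O–C bond between the C1 carbinol oxygen and the ring carbon para to the acyl group (the target is the hydroxide-opened form of a cis-fused dihydrofuran); the two prenyl C–C bonds at the one free ring carbon; the pair C2–C1′ and O–C1 together; finally the C6–O aryl ether.
2. Forward: (R)-carvone → cis-carveol → trans-carveol → cis-carvyl ether on the para-hydroxyl of phlorisobutyrophenone → one-pot [3,3] shift and phenol–alkene closure (the only ring made, a temporary dihydrofuran) → gem-diprenylation with dearomatisation → hydroxide removes the temporary ring.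
3. Enabling feature: on the cyclohexane, C1 (C(OH)Me), C2 (bonded to triketone carbon C1′) and C4 (isopropenyl) are all cis. An oxygen placed cis on C6 can pass the aryl group to C2 on its own face through the allyl unit C6–C1=C2, and the five-membered ring O–C1–C2–C1′–C(O) can only fuse cis.
4. Stereochemistry: C4 comes from (R)-carvone; the C6–O centre is set cis by Luche reduction and two Mitsunobu inversions; C2 by suprafacial chirality transfer; C1 by the cis ring fusion, and it is kept on ring opening because the C1–O bond is never broken.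

Key step: step 5

Remark: C1–C6 are the target's cyclohexane locants throughout (C6 is the carbinol carbon of carveol, C4 carries isopropenyl). Ar-1 to Ar-6 number the acylphloroglucinol ring from the isobutyryl-bearing carbon, so C1′ = Ar-3 and the para oxygen sits on Ar-4. CIP descriptors in names follow each compound's own nomenclature numbering. Compounds 10 and 11 are drawn as one enol tautomer of an equilibrating set.

**Step 1**
Reactants: 1 (R)-(−)-carvone
Product: 2 (1R,5R)-cis-carveol
Conditions: NaBH4, CeCl3·7H2O, MeOH, −20 °C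
Reagents that add atoms: none
Why: Luche reduction: cerium-activated 1,2-hydride delivery from the face anti to the C4 isopropenyl group (axial attack on the half-chair) should give the allylic alcohol with the new C6 hydroxyl cis to isopropenyl and leave both alkenes untouched.

**Step 2**
Reactants: 2 (1R,5R)-cis-carveol
Product: 3 (1S,5R)-trans-carvyl 4-nitrobenzoate
Conditions: 4-O2NC6H4CO2H, PPh3, DIAD, THF, 0 °C → rt
Reagents that add atoms: 4-nitrobenzoic acid, O=C(O)c1ccc(cc1)[N+](=O)[O-]
Why: Mitsunobu esterification: the carboxylate displaces the C6 alkoxyphosphonium ion by SN2 with inversion, placing the oxygen trans to isopropenyl, and the acidic pronucleophile keeps elimination and SN2′ leakage low.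

**Step 3**
Reactants: 3 (1S,5R)-trans-carvyl 4-nitrobenzoate
Product: 4 (1S,5R)-trans-carveol
Conditions: K2CO3 (0.2 equiv), MeOH, rt
Reagents that add atoms: none
Why: Base-catalysed transesterification (methanolysis) cleaves the acyl–oxygen bond of the activated nitrobenzoate, so the C6 configuration is untouched.

**Step 4**
Reactants: 4 (1S,5R)-trans-carveol; 5 phlorisobutyrophenone
Product: 6 4-O-[(1R,5R)-cis-carvyl]phlorisobutyrophenone, i.e. 1-(2,6-dihydroxy-4-{[(1R,5R)-2-methyl-5-(prop-1-en-2-yl)cyclohex-2-en-1-yl]oxy}phenyl)-2-methylpropan-1-one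
Conditions: PPh3, DIAD, THF–PhMe, 0 °C (betaine pre-formed), then 4 and 5 (1.5 equiv), 0 °C → rt
Reagents that add atoms: none
Why: Mitsunobu aryl-ether formation: the Ar-4 hydroxyl of 5 is the most acidic and the only one neither chelated to nor flanked by the acyl group, so it should be the one alkylated, and SN2 inversion at C6 brings the oxygen back to the face cis to isopropenyl.

**Step 5**
Reactants: 6 4-O-[(1R,5R)-cis-carvyl]phlorisobutyrophenone
Product: 8 1-[(5aR,8S,9aR)-1,3-dihydroxy-5a-methyl-8-(prop-1-en-2-yl)-5a,6,7,8,9,9a-hexahydrodibenzo[b,d]furan-2-yl]-2-methylpropan-1-one (linear cis-fused dihydrofuran diol), via ortho-cyclohexenyl phenol 7 (not isolated)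
Conditions: Eu(fod)3 (10 mol %), PhMe, 80–100 °C, Ar; then CSA (0.5 equiv), 0 → 23 °C, same flask
Reagents that add atoms: none
Why: Eu(III) coordination polarises the C6–O bond just enough for a concerted, suprafacial [3,3] shift (aromatic Claisen rearrangement) that forms C2–Ar-3 on the face the oxygen occupied, and enolisation returns phenol 7; the sulfonic acid then protonates C1=C6 at C6 and the free Ar-4 hydroxyl traps tertiary C1 (Markovnikov phenol–alkene hydroalkoxylation). The closest known reactions are the Eu(fod)3-catalysed Claisen rearrangement of cycloalkenyl aryl ethers with chirality transfer and the acid-catalysed closure of ortho-cycloalkenyl phenols to cis-hexahydrodibenzofurans. The one new ring, the dihydrofuran O–C1–C2–Ar-3–Ar-4, closes 5-exo-trig. C2 is set by the C6–O stereocentre through suprafaciality, so the aryl group arrives cis to the C4 isopropenyl group; C1 is set by the ring itself, because a five-membered ring fused to the cyclohexane can only close on the face that carries the aryl group. The step needs the concerted path to beat ionisation to the carvyl cation, which is Cs-symmetric and would erase both the cis relationship and the enantiopurity; the weak Lewis acid, the non-polar solvent and the two ring hydroxyls that make Ar-3 strongly nucleophilic favour the sigmatropic path. The isopropenyl group should survive because only the ring alkene has an internal nucleophile placed for a five-membered closure, and closure through the Ar-2 hydroxyl is disfavoured by its hydrogen bond to the ketone.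

**Step 6**
Reactants: 8 linear cis-fused dihydrofuran diol; 9 prenyl bromide
Product: 10 (5aR,8S,9aR)-3-hydroxy-5a-methyl-4,4-bis(3-methylbut-2-en-1-yl)-2-(2-methylpropanoyl)-8-(prop-1-en-2-yl)-5a,6,7,8,9,9a-hexahydrodibenzo[b,d]furan-1(4H)-one
Conditions: NaOMe (3 equiv), MeOH, 0 °C, Ar; 9 (2.3 equiv), 0 °C → rt; cold pH 4 work-up
Reagents that add atoms: none
Why: Dearomatising double C-alkylation of an acylphloroglucinol phenoxide (the reaction used for lupulone-type gem-diprenyl cores): Ar-5 is the only unsubstituted ring carbon and is ortho/para to both phenoxides, so both prenyl groups should enter there in the hydrogen-bonding solvent that disfavours O-alkylation, Ar-3 being shielded by the ring fusion and Ar-1 by the acyl group; no stereocentre is formed because the two new groups are identical.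

**Step 7**
Reactants: 10 dearomatised gem-diprenyl vinylogous ester
Product: 11 3,5-dihydroxy-4-[(1R,2R,5S)-2-hydroxy-2-methyl-5-(prop-1-en-2-yl)cyclohexyl]-6,6-bis(3-methylbut-2-en-1-yl)-2-(2-methylpropanoyl)cyclohexa-2,4-dien-1-one (CNP0324849.1)
Conditions: KOH (10 equiv), H2O–1,4-dioxane (1:1), degassed, 90 °C; then 0 °C, 0.5 M HCl to pH 4, immediate extraction
Reagents that add atoms: potassium hydroxide, [K+].[OH-]; water, O
Why: Saponification of a vinylogous ester by addition–elimination at sp2 carbon Ar-4: hydroxide adds to Ar-4, the tertiary alkoxide departs with its C1–O bond intact (retention at C1), and deprotonation of the new vinylogous acid makes the opening irreversible, while cold, brief acidification avoids acid-induced re-closure.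

**Compound list**

1 | (R)-(−)-carvone, (5R)-2-methyl-5-(prop-1-en-2-yl)cyclohex-2-en-1-one | C=C(C)[C@H]1CC(=O)C(C)=CC1 | starting material
2 | (1R,5R)-cis-carveol (OH cis to isopropenyl) | C=C(C)[C@H]1C[C@@H](O)C(C)=CC1 | intermediate
3 | (1S,5R)-trans-carvyl 4-nitrobenzoate | C=C(C)[C@H]1C[C@H](OC(=O)c2ccc(cc2)[N+](=O)[O-])C(C)=CC1 | intermediate
4 | (1S,5R)-trans-carveol (OH trans to isopropenyl) | C=C(C)[C@H]1C[C@H](O)C(C)=CC1 | intermediate
5 | phlorisobutyrophenone, 2-methyl-1-(2,4,6-trihydroxyphenyl)propan-1-one | CC(C)C(=O)c1c(O)cc(O)cc1O | starting material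
6 | 4-O-[(1R,5R)-cis-carvyl]phlorisobutyrophenone | C=C(C)[C@H]1C[C@@H](Oc2cc(O)c(C(=O)C(C)C)c(O)c2)C(C)=CC1 | intermediate
7 | 2-methyl-1-{2,4,6-trihydroxy-3-[(1S,5S)-2-methyl-5-(prop-1-en-2-yl)cyclohex-2-en-1-yl]phenyl}propan-1-one (aryl cis to isopropenyl) | C=C(C)[C@H]1CC=C(C)[C@@H](c2c(O)cc(O)c(C(=O)C(C)C)c2O)C1 | intermediate
8 | 1-[(5aR,8S,9aR)-1,3-dihydroxy-5a-methyl-8-(prop-1-en-2-yl)-5a,6,7,8,9,9a-hexahydrodibenzo[b,d]furan-2-yl]-2-methylpropan-1-one (ether oxygen para to acyl; O, aryl and isopropenyl all cis) | C=C(C)[C@H]1CC[C@@]2(C)Oc3cc(O)c(C(=O)C(C)C)c(O)c3[C@H]2C1 | intermediate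
9 | prenyl bromide, 1-bromo-3-methylbut-2-ene | CC(C)=CCBr | starting material
10 | (5aR,8S,9aR)-3-hydroxy-5a-methyl-4,4-bis(3-methylbut-2-en-1-yl)-2-(2-methylpropanoyl)-8-(prop-1-en-2-yl)-5a,6,7,8,9,9a-hexahydrodibenzo[b,d]furan-1(4H)-one | C=C(C)[C@H]1CC[C@@]2(C)OC3=C([C@H]2C1)C(=O)C(C(=O)C(C)C)=C(O)C3(CC=C(C)C)CC=C(C)C | intermediate
11 | 3,5-dihydroxy-4-[(1R,2R,5S)-2-hydroxy-2-methyl-5-(prop-1-en-2-yl)cyclohexyl]-6,6-bis(3-methylbut-2-en-1-yl)-2-(2-methylpropanoyl)cyclohexa-2,4-dien-1-one | C=C(C)[C@H]1CC[C@@](C)(O)[C@@H](C2=C(O)C(CC=C(C)C)(CC=C(C)C)C(=O)C(C(=O)C(C)C)=C2O)C1 | target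

**Step count and risks**

Total steps: 7. Longest linear sequence: 7 (from (R)-carvone); phlorisobutyrophenone and prenyl bromide enter at steps 4 and 6.

Steps most likely to fail:

1. Step 5. Ionisation of the allylic C6–O bond (helped by the acidic phenols and the good aryloxide leaving group) could outrun the concerted shift. That would bring loss of enantiopurity and of the cis relationship through the symmetric carvyl cation, elimination to a triene, or acid isomerisation of the isopropenyl group in the second stage. The fallback sets out from 6 and comes back at 8, with the phenols masked and the two events separated. TBSCl/imidazole/DMAP in DMF should give the 2,6-bis-silyl ether F1, which has no acidic hydroxyl and a poorer leaving group because the flanked ketone is twisted out of conjugation. A purely thermal Claisen rearrangement in N,N-diethylaniline at about 180 °C should give the bis-silylated ortho-cyclohexenyl phenol F2. Catalytic CSA in CH2Cl2 then closes the ring through the only free hydroxyl (Ar-4) to the bis-silylated dihydrofuran F3, and TBAF buffered with AcOH releases 8.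

2. Step 7. Hydroxide addition to Ar-4 may be too slow, because the substrate is an enolate under the conditions and Ar-4 sits next to the quaternary Ar-5; retro-Claisen loss of the isobutyryl group or re-closure during acidification could then take over. The fallback sets out from 6 and comes back at 11, moving the temporary ring to the other ortho oxygen so that the carbon to be attacked is flanked only by sp2 carbons. The Eu-catalysed shift is stopped before the acid stage and phenol 7 is isolated. TBSCl (2 equiv)/imidazole should silylate the Ar-4 and Ar-6 hydroxyls and leave the chelated, doubly flanked Ar-2 hydroxyl free, giving the 4,6-bis-silyl ether F5. Catalytic CSA can then close only through the Ar-2 oxygen, to the angular cis-fused dihydrofuran bis-silyl ether F6, and TBAF gives the angular diol F7. NaOMe/prenyl bromide doubly prenylates Ar-5, now lying between two hydroxylated carbons, to the angular vinylogous ester F8. Aqueous KOH opens F8 at Ar-2 to give 11.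

3. Step 4. SN2′ attack or ion-pair leakage at the activated allylic alcohol would erode configuration; elimination, etherification of an ortho hydroxyl or double etherification could also lower the return. The fallback sets out from 2 and comes back at 6, bypassing 3 and 4. ClCO2Me/pyridine gives cis-carvyl methyl carbonate F4. Pd2(dba)3 with the Trost DACH-phenyl ligand and phenol 5 in CH2Cl2 should form the ether by ionisation and attack both anti to palladium, i.e. net retention with the oxygen cis to isopropenyl. Because the π-allyl intermediate is Cs-symmetric, the ligand antipode alone decides which terminus is attacked; both antipodes would be tried and the one that delivers (1R,5R)-6 kept.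

**Further compounds**

F1 | step 5 | 2,6-bis-O-(tert-butyldimethylsilyl) ether of 6 | C=C(C)[C@H]1C[C@@H](Oc2cc(O[Si](C)(C)C(C)(C)C)c(C(=O)C(C)C)c(O[Si](C)(C)C(C)(C)C)c2)C(C)=CC1
F2 | step 5 | 2,6-bis-O-(tert-butyldimethylsilyl) ether of 7 (Ar-4 hydroxyl free) | C=C(C)[C@H]1CC=C(C)[C@@H](c2c(O)cc(O[Si](C)(C)C(C)(C)C)c(C(=O)C(C)C)c2O[Si](C)(C)C(C)(C)C)C1
F3 | step 5 | 1,3-bis-O-(tert-butyldimethylsilyl) ether of 8 | C=C(C)[C@H]1CC[C@@]2(C)Oc3cc(O[Si](C)(C)C(C)(C)C)c(C(=O)C(C)C)c(O[Si](C)(C)C(C)(C)C)c3[C@H]2C1
F4 | step 4 | (1R,5R)-cis-carvyl methyl carbonate | C=C(C)[C@H]1C[C@@H](OC(=O)OC)C(C)=CC1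
F5 | step 7 | 4,6-bis-O-(tert-butyldimethylsilyl) ether of 7 (Ar-2 hydroxyl free) | C=C(C)[C@H]1CC=C(C)[C@@H](c2c(O[Si](C)(C)C(C)(C)C)cc(O[Si](C)(C)C(C)(C)C)c(C(=O)C(C)C)c2O)C1
F6 | step 7 | 1-[(5aR,8S,9aR)-1,3-bis(tert-butyldimethylsilyloxy)-5a-methyl-8-(prop-1-en-2-yl)-5a,6,7,8,9,9a-hexahydrodibenzo[b,d]furan-4-yl]-2-methylpropan-1-one | C=C(C)[C@H]1CC[C@@]2(C)Oc3c(C(=O)C(C)C)c(O[Si](C)(C)C(C)(C)C)cc(O[Si](C)(C)C(C)(C)C)c3[C@H]2C1
F7 | step 7 | 1-[(5aR,8S,9aR)-1,3-dihydroxy-5a-methyl-8-(prop-1-en-2-yl)-5a,6,7,8,9,9a-hexahydrodibenzo[b,d]furan-4-yl]-2-methylpropan-1-one (angular isomer, ether oxygen ortho to acyl) | C=C(C)[C@H]1CC[C@@]2(C)Oc3c(C(=O)C(C)C)c(O)cc(O)c3[C@H]2C1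
F8 | step 7 | (5aR,8S,9aR)-3-hydroxy-5a-methyl-2,2-bis(3-methylbut-2-en-1-yl)-4-(2-methylpropanoyl)-8-(prop-1-en-2-yl)-5a,6,7,8,9,9a-hexahydrodibenzo[b,d]furan-1(2H)-one | C=C(C)[C@H]1CC[C@@]2(C)OC3=C([C@H]2C1)C(=O)C(CC=C(C)C)(CC=C(C)C)C(O)=C3C(=O)C(C)C
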